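**Retrosynthetic overview**
1. Target ⇐ 1(10)-epoxidation (last) and two esterifications (C3 with (R)-2-methylbutanoic acid, C8 with (2R,3R)-epoxyangelic acid made by Sharpless epoxidation) of a 3β,8β-dioxygenated heliangolide core.
2. Ten-membered carbocycle (formed second) ⇐ intramolecular Nozaki–Hiyama–Kishi closure of C3–C4 from a (Z)-vinyl iodide/aldehyde; C3 is then reset by oxidation/CBS reduction.
3. α-Methylene-γ-lactone (formed first) ⇐ lactonisation of C6–OH onto the C12 ester of the coupling product.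
4. Key C7–C8 bond ⇐ intermolecular Zn-Barbier carbonyl allylation of aldehyde 9 (C8–C10, C1–C3) with (Z)-2-(bromomethyl)enoate 23 (C4–C7, C11–C13), setting C7 and C8.
5. Fragments: 9 from but-3-yn-1-ol (Zr-catalysed carboalumination/oxirane); 23 from (R)-solketal (iodo-Wittig, vinylalumination, SN2′ bromination).

Assumption: (R)-solketal, (R)-2-methylbutanoic acid and angelic acid are taken as commercial; ring compounds are named with germacrane numbering (C1–C10 ring, C11–C13 lactone, C14 on C10, C15 on C4).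

**Step 1**
Reactants: 1 but-3-yn-1-ol
Product: 2 tert-butyl(but-3-yn-1-yloxy)dimethylsilane
Conditions: TBSCl, imidazole, CH2Cl2, 0 °C → rt
Reagents that add atoms: tert-butyldimethylsilyl chloride CC(C)(C)[Si](C)(C)Cl
Why: Standard silyl protection of the primary alcohol so that the alkyne can be carboaluminated.

**Step 2**
Reactants: 2 tert-butyl(but-3-yn-1-yloxy)dimethylsilane; 3 oxirane
Product: 6 (E)-6-[(tert-butyldimethylsilyl)oxy]-4-methylhex-3-en-1-ol, via alkenylalane 4 (not isolated), via lithium alanate 5 (not isolated)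
Conditions: Me3Al, Cp2ZrCl2 (20 mol%), CH2Cl2, 0 °C → rt; then n-BuLi, hexane/THF, −30 °C; oxirane, −30 °C → rt; aq. work-up
Reagents that add atoms: trimethylaluminium C[Al](C)C
Why: Negishi Zr-catalysed syn-methylalumination puts Me on the internal and Al on the terminal carbon, and the derived alanate opens oxirane with retention, fixing the (E)-trisubstituted C1=C10 alkene.

**Step 3**
Reactants: 6 (E)-6-[(tert-butyldimethylsilyl)oxy]-4-methylhex-3-en-1-ol
Product: 7 (E)-1-[(tert-butyldimethylsilyl)oxy]-6-[(4-methoxybenzyl)oxy]-3-methylhex-3-ene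
Conditions: NaH, PMBCl, TBAI (cat.), THF/DMF, 0 °C → rt
Reagents that add atoms: 4-methoxybenzyl chloride COc1ccc(CCl)cc1
Why: Williamson etherification gives a C3–O protecting group orthogonal to the silyl ethers used later.

**Step 4**
Reactants: 7 (E)-1-[(tert-butyldimethylsilyl)oxy]-6-[(4-methoxybenzyl)oxy]-3-methylhex-3-ene
Product: 8 (E)-6-[(4-methoxybenzyl)oxy]-3-methylhex-3-en-1-ol
Conditions: CSA (cat.), MeOH/CH2Cl2, 0 °C → rt
Reagents that add atoms: none
Why: Acid-catalysed methanolysis removes the primary TBS ether while the PMB ether and alkene are untouched.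

**Step 5**
Reactants: 8 (E)-6-[(4-methoxybenzyl)oxy]-3-methylhex-3-en-1-ol
Product: 9 (E)-6-[(4-methoxybenzyl)oxy]-3-methylhex-3-enal
Conditions: DMP, pyridine, CH2Cl2, 0 °C → rt (used crude)
Reagents that add atoms: none
Why: Buffered Dess–Martin oxidation gives the β,γ-unsaturated aldehyde without migration of the alkene into conjugation.

**Step 6**
Reactants: 10 [(4R)-2,2-dimethyl-1,3-dioxolan-4-yl]methanol
Product: 11 (4S)-2,2-dimethyl-1,3-dioxolane-4-carbaldehyde
Conditions: IBX, EtOAc, 75 °C; filter (used crude)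
Reagents that add atoms: none
Why: IBX oxidation with non-aqueous work-up gives the water-soluble, configurationally labile aldehyde without loss or racemisation (the descriptor changes from R to S only through CIP priorities).

**Step 7**
Reactants: 11 (4S)-2,2-dimethyl-1,3-dioxolane-4-carbaldehyde; 12 ethyltriphenylphosphonium bromide
Product: 16 (4R)-4-[(Z)-2-iodoprop-1-en-1-yl]-2,2-dimethyl-1,3-dioxolane, via ethylidene ylide 13 (not isolated), via iodoethylphosphonium iodide 14 (not isolated), via iodo ylide 15 (not isolated)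
Conditions: 12, n-BuLi, THF, 0 °C → rt; I2, −78 °C; NaHMDS, −20 °C; 11, −78 °C → rt
Reagents that add atoms: iodine II
Why: Stork–Zhao-type Wittig olefination with the α-iodo ylide gives the (Z)-2-iodoalkene (I cis to C6) under kinetic control, and the C6 stereocentre from the chiral pool is untouched at −78 °C.

**Step 8**
Reactants: 16 (4R)-4-[(Z)-2-iodoprop-1-en-1-yl]-2,2-dimethyl-1,3-dioxolane
Product: 17 (2R,3Z)-4-iodopent-3-ene-1,2-diol
Conditions: AcOH/H2O (4:1), 40 °C
Reagents that add atoms: none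
Why: Mild acetal hydrolysis liberates the diol without affecting the vinyl iodide.

**Step 9**
Reactants: 17 (2R,3Z)-4-iodopent-3-ene-1,2-diol
Product: 18 (2R,3Z)-4-iodo-1,2-bis[(triethylsilyl)oxy]pent-3-ene
Conditions: TESCl, imidazole, DMF, 0 °C → rt
Reagents that add atoms: chlorotriethylsilane CC[Si](CC)(CC)Cl
Why: Exhaustive silylation sets up the selective oxidative unmasking of the primary position.

**Step 10**
Reactants: 18 (2R,3Z)-4-iodo-1,2-bis[(triethylsilyl)oxy]pent-3-ene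
Product: 19 (2R,3Z)-4-iodo-2-[(triethylsilyl)oxy]pent-3-enal
Conditions: (COCl)2, DMSO, CH2Cl2, −78 °C; 18, −78 → −40 °C; Et3N, −78 → 0 °C (used crude)
Reagents that add atoms: none
Why: Under Swern conditions the primary TES ether is cleaved and oxidised in situ while the secondary TES ether survives, and the cold work-up preserves the α-stereocentre.

**Step 11**
Reactants: 19 (2R,3Z)-4-iodo-2-[(triethylsilyl)oxy]pent-3-enal; 20 methyl propiolate
Product: 22 methyl (3RS,4R,5Z)-3-hydroxy-6-iodo-2-methylidene-4-[(triethylsilyl)oxy]hept-5-enoate, via vinylalane 21 (not isolated)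
Conditions: DIBAL-H, NMO, THF, 0 °C; 20, 0 °C; then 19, 0 °C → rt; Rochelle-salt work-up
Reagents that add atoms: none
Why: Vinylalumination (hydroalumination of the propiolate, then carbonyl addition) gives the Morita–Baylis–Hillman-type adduct under non-basic conditions; the C7 carbinol configuration is irrelevant because it is destroyed in step 12.

**Step 12**
Reactants: 22 methyl (3RS,4R,5Z)-3-hydroxy-6-iodo-2-methylidene-4-[(triethylsilyl)oxy]hept-5-enoate
Product: 23 methyl (2Z,4S,5Z)-2-(bromomethyl)-6-iodo-4-[(triethylsilyl)oxy]hepta-2,5-dienoate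
Conditions: NBS, Me2S, CH2Cl2, 0 °C → rt
Reagents that add atoms: N-bromosuccinimide O=C1CCC(=O)N1Br
Why: Corey–Kim-type activation followed by SN2′ bromide attack gives the thermodynamically preferred conjugated (Z)-allylic bromide (C6 cis to CH2Br); C6 is unchanged (S only through CIP priorities).

**Step 13**
Reactants: 9 (E)-6-[(4-methoxybenzyl)oxy]-3-methylhex-3-enal; 23 methyl (2Z,4S,5Z)-2-(bromomethyl)-6-iodo-4-[(triethylsilyl)oxy]hepta-2,5-dienoate
Product: 24 methyl (3R,4R,6E)-4-hydroxy-3-[(1S,2Z)-3-iodo-1-[(triethylsilyl)oxy]but-2-en-1-yl]-9-[(4-methoxybenzyl)oxy]-6-methyl-2-methylidenenon-6-enoate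
Conditions: Zn dust, THF/sat. aq. NH4Cl (3:1), 0 °C → rt
Reagents that add atoms: none
Why: Barbier-type carbonyl allylation in which the 2-(methoxycarbonyl)allylzinc reacts at C7 through a Zimmerman–Traxler chair, the (Z)-disposed C6 substituent giving the 7,8-syn adduct (C8 R), while A(1,3) strain holds C6–H in the alkene plane so the aldehyde adds anti to the bulky OTES group (C7 R).

**Step 14**
Reactants: 24 Barbier adduct (C8–OH)
Product: 25 methyl (3R,4R,6E)-4-[(tert-butyldimethylsilyl)oxy]-3-[(1S,2Z)-3-iodo-1-[(triethylsilyl)oxy]but-2-en-1-yl]-9-[(4-methoxybenzyl)oxy]-6-methyl-2-methylidenenon-6-enoate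
Conditions: TBSOTf, 2,6-lutidine, CH2Cl2, −78 → 0 °C
Reagents that add atoms: tert-butyldimethylsilyl triflate CC(C)(C)[Si](C)(C)OS(=O)(=O)C(F)(F)F
Why: Fast non-nucleophilic silylation blocks C8–OH before it can form the unwanted 8,12-lactone.

**Step 15**
Reactants: 25 C8-OTBS/C6-OTES methyl ester
Product: 27 (4S,5S)-4-[(1R,3E)-1-[(tert-butyldimethylsilyl)oxy]-6-[(4-methoxybenzyl)oxy]-3-methylhex-3-en-1-yl]-5-[(1Z)-2-iodoprop-1-en-1-yl]-3-methylideneoxolan-2-one, via hydroxy ester 26 (not isolated)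
Conditions: PPTS, MeOH/CH2Cl2, 0 °C → rt; then PPTS (cat.), toluene, 50 °C
Reagents that add atoms: none
Why: The TES ether is cleaved selectively beside TBS and PMB, and the freed C6–OH lactonises onto the γ-ester with retention to give the trans-disubstituted α-methylene-γ-butyrolactone.

**Step 16**
Reactants: 27 PMB-protected lactone
Product: 28 (4S,5S)-4-[(1R,3E)-1-[(tert-butyldimethylsilyl)oxy]-6-hydroxy-3-methylhex-3-en-1-yl]-5-[(1Z)-2-iodoprop-1-en-1-yl]-3-methylideneoxolan-2-one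
Conditions: DDQ, CH2Cl2/pH 7 buffer (10:1), 0 °C → rt
Reagents that add atoms: none
Why: Oxidative PMB cleavage is neutral and leaves the vinyl iodide, TBS ether and enoate intact.

**Step 17**
Reactants: 28 primary alcohol
Product: 29 (3E,6R)-6-[(tert-butyldimethylsilyl)oxy]-6-[(2S,3S)-2-[(1Z)-2-iodoprop-1-en-1-yl]-4-methylidene-5-oxooxolan-3-yl]-3-methylhex-3-enal
Conditions: DMP, pyridine, CH2Cl2, 0 °C (used crude)
Reagents that add atoms: none
Why: Buffered Dess–Martin oxidation gives the sensitive β,γ-unsaturated aldehyde for immediate cyclisation.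

**Step 18**
Reactants: 29 iodo-aldehyde
Product: 30 8β-[(tert-butyldimethylsilyl)oxy]-3-hydroxygermacra-1(10)E,4Z,11(13)-trien-12,6α-olide (C3 epimers)
Conditions: CrCl2 (10 equiv), NiCl2 (0.1 equiv), degassed DMSO/THF, 0.003 M, slow addition, rt
Reagents that add atoms: none
Why: Intramolecular Nozaki–Hiyama–Kishi alkenylation at high dilution closes the ten-membered ring with retention of the (Z)-alkene and tolerance of the lactone; the C3 carbinol is not reliably controlled here and is reset in steps 19–20.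

**Step 19**
Reactants: 30 C3 allylic alcohols
Product: 31 8β-[(tert-butyldimethylsilyl)oxy]-3-oxogermacra-1(10)E,4Z,11(13)-trien-12,6α-olide
Conditions: DMP, pyridine, CH2Cl2, 0 °C → rt
Reagents that add atoms: none
Why: Dess–Martin oxidation converges both epimers to one enone under non-basic conditions that do not move the β,γ-alkene.

**Step 20**
Reactants: 31 macrocyclic enone
Product: 32 8β-[(tert-butyldimethylsilyl)oxy]-3β-hydroxygermacra-1(10)E,4Z,11(13)-trien-12,6α-olide (3S)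
Conditions: (R)-Me-CBS (0.5 equiv), catecholborane, toluene, −78 °C
Reagents that add atoms: none
Why: Corey–Bakshi–Shibata reduction, with the alkenyl side as the large and C2H2 as the small group, delivers hydride under catalyst control to give the 3S alcohol, and catecholborane at −78 °C spares the lactone and alkenes.

**Step 21**
Reactants: 32 3β-alcohol; 33 (R)-2-methylbutanoic acid
Product: 34 8β-[(tert-butyldimethylsilyl)oxy]-3β-[(2R)-2-methylbutanoyloxy]germacra-1(10)E,4Z,11(13)-trien-12,6α-olide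
Conditions: 33, DCC, DMAP (cat.), CH2Cl2, 0 °C → rt
Reagents that add atoms: none
Why: Steglich esterification acylates the allylic alcohol with retention, and low temperature with catalytic DMAP avoids epimerising the acid α-centre.

**Step 22**
Reactants: 34 C8 silyl ether
Product: 35 8β-hydroxy-3β-[(2R)-2-methylbutanoyloxy]germacra-1(10)E,4Z,11(13)-trien-12,6α-olide
Conditions: HF·pyridine, pyridine, THF, 0 °C → rt
Reagents that add atoms: none
Why: Buffered fluoride desilylation frees C8–OH without touching the esters or the lactone.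

**Step 23**
Reactants: 36 angelic acid
Product: 37 (Z)-2-methylbut-2-en-1-ol
Conditions: LiAlH4, Et2O, 0 °C
Reagents that add atoms: none
Why: Hydride reduction of the acid gives the allylic alcohol with the (Z)-geometry retained.

**Step 24**
Reactants: 37 (Z)-2-methylbut-2-en-1-ol
Product: 38 [(2S,3R)-2,3-dimethyloxiran-2-yl]methanol
Conditions: Ti(OiPr)4 (10 mol%), L-(+)-DET (12 mol%), TBHP, 4 Å MS, CH2Cl2, −20 °C
Reagents that add atoms: tert-butyl hydroperoxide CC(C)(C)OO
Why: Sharpless asymmetric epoxidation with L-(+)-tartrate delivers oxygen to the face that gives the 2S carbinol-bearing carbon, and the (Z)-alkene geometry fixes C3 as R.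

**Step 25**
Reactants: 38 [(2S,3R)-2,3-dimethyloxiran-2-yl]methanol
Product: 39 (2R,3R)-2,3-dimethyloxirane-2-carboxylic acid
Conditions: RuCl3·xH2O (2 mol%), NaIO4, MeCN/EtOAc/H2O, 0 °C → rt
Reagents that add atoms: sodium periodate [Na+].[O-]I(=O)(=O)=O
Why: Catalytic RuO4 oxidation takes the primary alcohol to the acid without opening the epoxide (both centres retained; C2 becomes R only through CIP priorities).

**Step 26**
Reactants: 35 8β-alcohol; 39 (2R,3R)-2,3-dimethyloxirane-2-carboxylic acid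
Product: 41 8β-[(2R,3R)-2,3-epoxy-2-methylbutanoyloxy]-3β-[(2R)-2-methylbutanoyloxy]germacra-1(10)E,4Z,11(13)-trien-12,6α-olide, via mixed anhydride 40 (not isolated)
Conditions: 39, 2,4,6-trichlorobenzoyl chloride, Et3N, THF, rt; then 35, DMAP, toluene, rt → 40 °C
Reagents that add atoms: none
Why: Yamaguchi esterification is the standard method for coupling a hindered α,α-disubstituted acid to a hindered secondary alcohol, with retention at C8 and in the acid.

**Step 27**
Reactants: 41 diester triene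
Product: 42 (1R,3S,4Z,6R,7R,8R,10R)-1β,10α-epoxy-8β-[(2R,3R)-2,3-epoxy-2-methylbutanoyloxy]-3β-[(2R)-2-methylbutanoyloxy]germacra-4,11(13)-dien-12,6α-olide
Conditions: mCPBA, NaHCO3, CH2Cl2, 0 °C
Reagents that add atoms: meta-chloroperoxybenzoic acid OOC(=O)c1cccc(Cl)c1
Why: Prilezhaev epoxidation attacks only the electron-rich 1(10)-alkene (the 4,5-alkene is flanked by two acyloxy groups and the enoate is inert), from its exposed outer face in the C14-up conformer, giving the 1β,10α (1R,10R) epoxide as in related germacranolides.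

**Compound list**
1 | but-3-yn-1-ol | C#CCCO | starting material
2 | tert-butyl(but-3-yn-1-yloxy)dimethylsilane | C#CCCO[Si](C)(C)C(C)(C)C | intermediate
3 | oxirane (ethylene oxide) | C1CO1 | starting material
4 | [(E)-4-[(tert-butyldimethylsilyl)oxy]-2-methylbut-1-en-1-yl]dimethylalumane | C[Al](C)/C=C(\C)CCO[Si](C)(C)C(C)(C)C | intermediate
5 | lithium butyl[(E)-4-[(tert-butyldimethylsilyl)oxy]-2-methylbut-1-en-1-yl]dimethylalanate | [Li+].CCCC[Al-](C)(C)/C=C(\C)CCO[Si](C)(C)C(C)(C)C | intermediate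
6 | (E)-6-[(tert-butyldimethylsilyl)oxy]-4-methylhex-3-en-1-ol | OCC/C=C(\C)CCO[Si](C)(C)C(C)(C)C | intermediate
7 | (E)-1-[(tert-butyldimethylsilyl)oxy]-6-[(4-methoxybenzyl)oxy]-3-methylhex-3-ene | COc1ccc(COCC/C=C(\C)CCO[Si](C)(C)C(C)(C)C)cc1 | intermediate
8 | (E)-6-[(4-methoxybenzyl)oxy]-3-methylhex-3-en-1-ol | COc1ccc(COCC/C=C(\C)CCO)cc1 | intermediate
9 | (E)-6-[(4-methoxybenzyl)oxy]-3-methylhex-3-enal | COc1ccc(COCC/C=C(\C)CC=O)cc1 | intermediate
10 | [(4R)-2,2-dimethyl-1,3-dioxolan-4-yl]methanol, (R)-solketal | CC1(C)O[C@@H](CO1)CO | starting material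
11 | (4S)-2,2-dimethyl-1,3-dioxolane-4-carbaldehyde | CC1(C)O[C@@H](CO1)C=O | intermediate
12 | ethyltriphenylphosphonium bromide | CC[P+](c1ccccc1)(c1ccccc1)c1ccccc1.[Br-] | starting material
13 | ethylidene(triphenyl)phosphorane | CC=P(c1ccccc1)(c1ccccc1)c1ccccc1 | intermediate
14 | (1-iodoethyl)triphenylphosphonium iodide | CC(I)[P+](c1ccccc1)(c1ccccc1)c1ccccc1.[I-] | intermediate
15 | (1-iodoethylidene)triphenylphosphorane | CC(I)=P(c1ccccc1)(c1ccccc1)c1ccccc1 | intermediate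
16 | (4R)-4-[(Z)-2-iodoprop-1-en-1-yl]-2,2-dimethyl-1,3-dioxolane | CC1(C)O[C@@H](CO1)/C=C(/C)I | intermediate
17 | (2R,3Z)-4-iodopent-3-ene-1,2-diol | OC[C@H](O)/C=C(/C)I | intermediate
18 | (2R,3Z)-4-iodo-1,2-bis[(triethylsilyl)oxy]pent-3-ene | CC[Si](CC)(CC)OC[C@H](O[Si](CC)(CC)CC)/C=C(/C)I | intermediate
19 | (2R,3Z)-4-iodo-2-[(triethylsilyl)oxy]pent-3-enal | O=C[C@H](O[Si](CC)(CC)CC)/C=C(/C)I | intermediate
20 | methyl propiolate | C#CC(=O)OC | starting material
21 | methyl 2-(diisobutylalumanyl)prop-2-enoate | COC(=O)C(=C)[Al](CC(C)C)CC(C)C | intermediate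
22 | methyl (3RS,4R,5Z)-3-hydroxy-6-iodo-2-methylidene-4-[(triethylsilyl)oxy]hept-5-enoate | COC(=O)C(=C)C(O)[C@H](O[Si](CC)(CC)CC)/C=C(/C)I | intermediate
23 | methyl (2Z,4S,5Z)-2-(bromomethyl)-6-iodo-4-[(triethylsilyl)oxy]hepta-2,5-dienoate | COC(=O)/C(CBr)=C/[C@H](O[Si](CC)(CC)CC)/C=C(/C)I | intermediate
24 | methyl (3R,4R,6E)-4-hydroxy-3-[(1S,2Z)-3-iodo-1-[(triethylsilyl)oxy]but-2-en-1-yl]-9-[(4-methoxybenzyl)oxy]-6-methyl-2-methylidenenon-6-enoate | C=C(C(=O)OC)[C@@H]([C@H](O[Si](CC)(CC)CC)/C=C(/C)I)[C@H](O)C/C(C)=C/CCOCc1ccc(OC)cc1 | intermediate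
25 | methyl (3R,4R,6E)-4-[(tert-butyldimethylsilyl)oxy]-3-[(1S,2Z)-3-iodo-1-[(triethylsilyl)oxy]but-2-en-1-yl]-9-[(4-methoxybenzyl)oxy]-6-methyl-2-methylidenenon-6-enoate | C=C(C(=O)OC)[C@@H]([C@H](O[Si](CC)(CC)CC)/C=C(/C)I)[C@H](O[Si](C)(C)C(C)(C)C)C/C(C)=C/CCOCc1ccc(OC)cc1 | intermediate
26 | methyl (3S,4R,6E)-4-[(tert-butyldimethylsilyl)oxy]-3-[(1S,2Z)-1-hydroxy-3-iodobut-2-en-1-yl]-9-[(4-methoxybenzyl)oxy]-6-methyl-2-methylidenenon-6-enoate | C=C(C(=O)OC)[C@@H]([C@H](O)/C=C(/C)I)[C@H](O[Si](C)(C)C(C)(C)C)C/C(C)=C/CCOCc1ccc(OC)cc1 | intermediate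
27 | (4S,5S)-4-[(1R,3E)-1-[(tert-butyldimethylsilyl)oxy]-6-[(4-methoxybenzyl)oxy]-3-methylhex-3-en-1-yl]-5-[(1Z)-2-iodoprop-1-en-1-yl]-3-methylideneoxolan-2-one | C=C1C(=O)O[C@H](/C=C(/C)I)[C@H]1[C@H](O[Si](C)(C)C(C)(C)C)C/C(C)=C/CCOCc1ccc(OC)cc1 | intermediate
28 | (4S,5S)-4-[(1R,3E)-1-[(tert-butyldimethylsilyl)oxy]-6-hydroxy-3-methylhex-3-en-1-yl]-5-[(1Z)-2-iodoprop-1-en-1-yl]-3-methylideneoxolan-2-one | C=C1C(=O)O[C@H](/C=C(/C)I)[C@H]1[C@H](O[Si](C)(C)C(C)(C)C)C/C(C)=C/CCO | intermediate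
29 | (3E,6R)-6-[(tert-butyldimethylsilyl)oxy]-6-[(2S,3S)-2-[(1Z)-2-iodoprop-1-en-1-yl]-4-methylidene-5-oxooxolan-3-yl]-3-methylhex-3-enal | C=C1C(=O)O[C@H](/C=C(/C)I)[C@H]1[C@H](O[Si](C)(C)C(C)(C)C)C/C(C)=C/CC=O | intermediate
30 | 8β-[(tert-butyldimethylsilyl)oxy]-3-hydroxygermacra-1(10)E,4Z,11(13)-trien-12,6α-olide, C3 epimers (H-6β, H-7α) | C=C1C(=O)O[C@@H]2/C=C(/C)C(O)C/C=C(\C)C[C@@H](O[Si](C)(C)C(C)(C)C)[C@@H]12 | intermediate
31 | 8β-[(tert-butyldimethylsilyl)oxy]-3-oxogermacra-1(10)E,4Z,11(13)-trien-12,6α-olide | C=C1C(=O)O[C@@H]2/C=C(/C)C(=O)C/C=C(\C)C[C@@H](O[Si](C)(C)C(C)(C)C)[C@@H]12 | intermediate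
32 | (3S)-8β-[(tert-butyldimethylsilyl)oxy]-3β-hydroxygermacra-1(10)E,4Z,11(13)-trien-12,6α-olide | C=C1C(=O)O[C@@H]2/C=C(/C)[C@@H](O)C/C=C(\C)C[C@@H](O[Si](C)(C)C(C)(C)C)[C@@H]12 | intermediate
33 | (R)-2-methylbutanoic acid | CC[C@@H](C)C(=O)O | starting material
34 | 8β-[(tert-butyldimethylsilyl)oxy]-3β-[(2R)-2-methylbutanoyloxy]germacra-1(10)E,4Z,11(13)-trien-12,6α-olide | C=C1C(=O)O[C@@H]2/C=C(/C)[C@@H](OC(=O)[C@H](C)CC)C/C=C(\C)C[C@@H](O[Si](C)(C)C(C)(C)C)[C@@H]12 | intermediate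
35 | 8β-hydroxy-3β-[(2R)-2-methylbutanoyloxy]germacra-1(10)E,4Z,11(13)-trien-12,6α-olide | C=C1C(=O)O[C@@H]2/C=C(/C)[C@@H](OC(=O)[C@H](C)CC)C/C=C(\C)C[C@@H](O)[C@@H]12 | intermediate
36 | angelic acid, (Z)-2-methylbut-2-enoic acid | C/C=C(/C)C(=O)O | starting material
37 | (Z)-2-methylbut-2-en-1-ol | C/C=C(/C)CO | intermediate
38 | [(2S,3R)-2,3-dimethyloxiran-2-yl]methanol | OC[C@]1(C)O[C@@H]1C | intermediate
39 | (2R,3R)-2,3-dimethyloxirane-2-carboxylic acid | OC(=O)[C@]1(C)O[C@@H]1C | intermediate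
40 | (2R,3R)-2,3-dimethyloxirane-2-carboxylic 2,4,6-trichlorobenzoic anhydride | Clc1cc(Cl)c(C(=O)OC(=O)[C@]2(C)O[C@@H]2C)c(Cl)c1 | intermediate
41 | 8β-[(2R,3R)-2,3-epoxy-2-methylbutanoyloxy]-3β-[(2R)-2-methylbutanoyloxy]germacra-1(10)E,4Z,11(13)-trien-12,6α-olide | C=C1C(=O)O[C@@H]2/C=C(/C)[C@@H](OC(=O)[C@H](C)CC)C/C=C(\C)C[C@@H](OC(=O)[C@]3(C)O[C@@H]3C)[C@@H]12 | intermediate
42 | (1R,3S,4Z,6R,7R,8R,10R)-1β,10α-epoxy-8β-[(2R,3R)-2,3-epoxy-2-methylbutanoyloxy]-3β-[(2R)-2-methylbutanoyloxy]germacra-4,11(13)-dien-12,6α-olide | C=C1C(=O)O[C@@H]2/C=C(/C)[C@@H](OC(=O)[C@H](C)CC)C[C@H]3O[C@]3(C)C[C@@H](OC(=O)[C@]3(C)O[C@@H]3C)[C@@H]12 | target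

**Totals**
Total step count: 27. Longest linear sequence: 19 steps (10 → 42 through steps 6–22, 26 and 27).

**Three steps most likely to fail**

Step 13 (facial selectivity of the allylation with respect to C6). The 7,8-syn relationship is secure, but the anti-to-OTES facial preference rests on a steric model. If the aldehyde instead adds syn to the OTES group, the fallback sets out from aldehyde 9 and couples it under the same zinc conditions with the enantiomeric bromide methyl (2Z,4R,5Z)-2-(bromomethyl)-6-iodo-4-[(triethylsilyl)oxy]hepta-2,5-dienoate F1 (made as 23 but from (S)-solketal). This gives the 6-epi adduct F2, which has the correct C7 and C8 but the wrong C6. Silylation with TBSOTf gives the 6-epi silyl ether F3, Me3SnOH cleaves the methyl ester to the acid F4, and PPTS/MeOH removes the TES group to give the hydroxy acid F5. A Mitsunobu lactonisation (PPh3, DIAD, toluene) then closes the γ-lactone with inversion at C6, and the fallback comes back to the route at lactone 27.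

Step 18 (ten-membered ring closure). If the trans-fused lactone makes the seco-aldehyde 29 too strained to close and oligomers dominate, the order of ring formation is reversed. The fallback sets out from 25: DDQ removes the PMB group to give the open-chain alcohol F6, DMP/pyridine gives the open-chain aldehyde F7, and the Ni/Cr cyclisation is run on this more flexible ester to give the carbocyclic hydroxy ester F8. PPTS/MeOH then removes the TES group and the freed C6–OH lactonises onto the ester, which comes back to the route at 30.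

Step 20 (catalyst-controlled reduction inside the macrocycle). If the CBS catalyst is mismatched with the ring conformation or 1,4-reduction competes, oxidation–reduction is abandoned. The fallback sets out from the NHK mixture 30 and separates the epimers by chromatography. The 3S epimer is 32 and goes on through step 21. The 3R epimer, (3R)-8β-[(tert-butyldimethylsilyl)oxy]-3α-hydroxygermacra-1(10)E,4Z,11(13)-trien-12,6α-olide F9, is esterified with acid 33 under Mitsunobu conditions (PPh3, DIAD, toluene, 0 °C) with inversion, which comes back to the route at 34.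

**Further compounds**
F1 | step 13 | methyl (2Z,4R,5Z)-2-(bromomethyl)-6-iodo-4-[(triethylsilyl)oxy]hepta-2,5-dienoate | COC(=O)/C(CBr)=C/[C@@H](O[Si](CC)(CC)CC)/C=C(/C)I
F2 | step 13 | methyl (3R,4R,6E)-4-hydroxy-3-[(1R,2Z)-3-iodo-1-[(triethylsilyl)oxy]but-2-en-1-yl]-9-[(4-methoxybenzyl)oxy]-6-methyl-2-methylidenenon-6-enoate | C=C(C(=O)OC)[C@@H]([C@@H](O[Si](CC)(CC)CC)/C=C(/C)I)[C@H](O)C/C(C)=C/CCOCc1ccc(OC)cc1
F3 | step 13 | methyl (3R,4R,6E)-4-[(tert-butyldimethylsilyl)oxy]-3-[(1R,2Z)-3-iodo-1-[(triethylsilyl)oxy]but-2-en-1-yl]-9-[(4-methoxybenzyl)oxy]-6-methyl-2-methylidenenon-6-enoate | C=C(C(=O)OC)[C@@H]([C@@H](O[Si](CC)(CC)CC)/C=C(/C)I)[C@H](O[Si](C)(C)C(C)(C)C)C/C(C)=C/CCOCc1ccc(OC)cc1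
F4 | step 13 | (3R,4R,6E)-4-[(tert-butyldimethylsilyl)oxy]-3-[(1R,2Z)-3-iodo-1-[(triethylsilyl)oxy]but-2-en-1-yl]-9-[(4-methoxybenzyl)oxy]-6-methyl-2-methylidenenon-6-enoic acid | C=C(C(=O)O)[C@@H]([C@@H](O[Si](CC)(CC)CC)/C=C(/C)I)[C@H](O[Si](C)(C)C(C)(C)C)C/C(C)=C/CCOCc1ccc(OC)cc1
F5 | step 13 | (3S,4R,6E)-4-[(tert-butyldimethylsilyl)oxy]-3-[(1R,2Z)-1-hydroxy-3-iodobut-2-en-1-yl]-9-[(4-methoxybenzyl)oxy]-6-methyl-2-methylidenenon-6-enoic acid | C=C(C(=O)O)[C@@H]([C@@H](O)/C=C(/C)I)[C@H](O[Si](C)(C)C(C)(C)C)C/C(C)=C/CCOCc1ccc(OC)cc1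
F6 | step 18 | methyl (3R,4R,6E)-4-[(tert-butyldimethylsilyl)oxy]-9-hydroxy-3-[(1S,2Z)-3-iodo-1-[(triethylsilyl)oxy]but-2-en-1-yl]-6-methyl-2-methylidenenon-6-enoate | C=C(C(=O)OC)[C@@H]([C@H](O[Si](CC)(CC)CC)/C=C(/C)I)[C@H](O[Si](C)(C)C(C)(C)C)C/C(C)=C/CCO
F7 | step 18 | methyl (3R,4R,6E)-4-[(tert-butyldimethylsilyl)oxy]-3-[(1S,2Z)-3-iodo-1-[(triethylsilyl)oxy]but-2-en-1-yl]-6-methyl-2-methylidene-9-oxonon-6-enoate | C=C(C(=O)OC)[C@@H]([C@H](O[Si](CC)(CC)CC)/C=C(/C)I)[C@H](O[Si](C)(C)C(C)(C)C)C/C(C)=C/CC=O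
F8 | step 18 | methyl 8β-[(tert-butyldimethylsilyl)oxy]-3-hydroxy-6α-[(triethylsilyl)oxy]germacra-1(10)E,4Z,11(13)-trien-12-oate, C3 epimers | C=C(C(=O)OC)[C@H]1[C@H](O[Si](CC)(CC)CC)/C=C(/C)C(O)C/C=C(\C)C[C@H]1O[Si](C)(C)C(C)(C)C
F9 | step 20 | (3R)-8β-[(tert-butyldimethylsilyl)oxy]-3α-hydroxygermacra-1(10)E,4Z,11(13)-trien-12,6α-olide | C=C1C(=O)O[C@@H]2/C=C(/C)[C@H](O)C/C=C(\C)C[C@@H](O[Si](C)(C)C(C)(C)C)[C@@H]12
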